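**Plan** (carotenoid numbering; primes mark the ε half)
- Cuts: first both O–palmitoyl bonds. Then C11=C12 (Wittig: C15 epoxy-dienal + C25 phosphonium salt), C11'=C12' (Wittig: C15 ε-salt + C10 dialdehyde) and C7=C8 (HWE). Last, C5–C6 and C6–O are cut together.
- Enabling feature: the oxirane (O, C5, C6) and the cyclohexane (C1–C6) share the C5–C6 bond. C5 carries only CH3 and C4, so it is a latent methyl ketone. C6 carries C7, a latent carboxyl carbon that acidifies C6–H. Both rings therefore open to one acyclic α-chloro-ε-keto ester.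
- Forward: the ε ring is bought in α-ionone. C7–C6–C1–C2–C3 comes from 3,3-dimethylpent-4-enoic acid and C4–C5–C18 from a methallyl unit. An intramolecular Darzens reaction then closes carbocycle and oxirane in one operation, and no ring is formed afterwards. The chain is joined C10→C15, then C15+C10→C25, then C25+C15.
- Stereochemistry: C3 is set by methallylboration and is relayed to C5 and C6 in the Darzens chair. The C3'/C6' trans relation comes from a P450 hydroxylation and its absolute sense from a lipase resolution. The new C=C bonds are E by HWE/Wittig plus thermal equilibration.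

Key step: step 7

Remark on the chemistry: the chlorine-bearing carbon in 6–8 and C9' in 21 are carried as epimer mixtures, because steps 7 and 16 erase these centres.

**Route**

Step 1
Reactants: 1 3,3-dimethylpent-4-enoic acid
Product: 2 tert-butyl 3,3-dimethylpent-4-enoate
Conditions: Boc2O, DMAP (cat.), t-BuOH, 30 °C
Reagents that add atoms: di-tert-butyl dicarbonate, CC(C)(C)OC(=O)OC(=O)OC(C)(C)C
Why: DMAP-catalysed esterification via the mixed carbonic anhydride should give the tert-butyl ester, chosen because it will not lactonise onto the C3 hydroxyl after step 3 and resists acyl attack in step 7.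

Step 2
Reactants: 2 tert-butyl 3,3-dimethylpent-4-enoate
Product: 3 tert-butyl 3,3-dimethyl-5-oxopentanoate
Conditions: PdCl2(PhCN)2 (cat.), CuCl2·2H2O (cat.), AgNO2 (cat.), O2 (1 atm), t-BuOH/MeNO2, rt
Reagents that add atoms: dioxygen, O=O
Why: The nitrite-modified, aldehyde-selective Wacker oxidation should place oxygen on the terminal carbon, because the quaternary allylic carbon C1 disfavours attack at the internal position, giving the C3 aldehyde with the ester untouched.

Step 3
Reactants: 3 tert-butyl 3,3-dimethyl-5-oxopentanoate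
Product: 4 tert-butyl (5R)-5-hydroxy-3,3,7-trimethyloct-7-enoate
Conditions: (+)-Ipc2BOMe [from (−)-α-pinene], methallylMgCl, Et2O, −78 °C → rt; then 3, −78 °C; then NaOH, H2O2, 0 °C
Reagents that add atoms: methallylmagnesium chloride, CC(=C)C[Mg]Cl
Why: Brown-type asymmetric methallylboration through a closed chair transition state should set C3, the isopinocampheyl groups from (−)-α-pinene directing attack to the aldehyde face that gives the (5R) carbinol (the later 3S centre), while the isopropenyl group is a masked C5 methyl ketone.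

Step 4
Reactants: 4 tert-butyl (5R)-5-hydroxy-3,3,7-trimethyloct-7-enoate
Product: 5 tert-butyl (5R)-5-[(tert-butyldimethylsilyl)oxy]-3,3,7-trimethyloct-7-enoate
Conditions: TBSCl, imidazole, DMF, rt
Reagents that add atoms: tert-butyldimethylsilyl chloride, CC(C)(C)[Si](C)(C)Cl
Why: Imidazole-promoted silylation masks the C3 hydroxyl as a bulky, non-chelating, base-stable ether that is a poor leaving group in step 7.

Step 5
Reactants: 5 tert-butyl (5R)-5-[(tert-butyldimethylsilyl)oxy]-3,3,7-trimethyloct-7-enoate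
Product: 6 tert-butyl (5R)-5-[(tert-butyldimethylsilyl)oxy]-2-chloro-3,3,7-trimethyloct-7-enoate (C2 epimers)
Conditions: LDA, THF, −78 °C; enolate added to NCS, THF, −78 °C; then H2O
Reagents that add atoms: N-chlorosuccinimide, O=C1CCC(=O)N1Cl
Why: Electrophilic α-chlorination of the lithium ester enolate puts the leaving group on C6, a neopentyl carbon that SN2 chemistry could not reach, and the epimer mixture is harmless because step 7 passes through the planar enolate.

Step 6
Reactants: 6 tert-butyl (5R)-5-[(tert-butyldimethylsilyl)oxy]-2-chloro-3,3,7-trimethyloct-7-enoate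
Product: 8 tert-butyl (5S)-5-[(tert-butyldimethylsilyl)oxy]-2-chloro-3,3-dimethyl-7-oxooctanoate, via secondary ozonide 7 (not isolated)
Conditions: O3, CH2Cl2, −78 °C; then Me2S, −78 °C → rt
Reagents that add atoms: ozone, [O-][O+]=O
Why: Ozonolysis with reductive work-up cleaves the only C=C bond and unmasks the C5 methyl ketone, since silyl ether, chloride and ester are inert to ozone (the descriptor changes only through CIP priorities).

Step 7
Reactants: 8 tert-butyl (5S)-5-[(tert-butyldimethylsilyl)oxy]-2-chloro-3,3-dimethyl-7-oxooctanoate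
Product: 10 tert-butyl (1S,4S,6R)-4-[(tert-butyldimethylsilyl)oxy]-2,2,6-trimethyl-7-oxabicyclo[4.1.0]heptane-1-carboxylate, via chlorohydrin alkoxide 9 (not isolated)
Conditions: KOt-Bu, THF/t-BuOH, −40 → 0 °C
Reagents that add atoms: none
Why: tert-Butoxide reversibly removes the most acidic proton, C6–H between chlorine and ester, the planar enolate (which erases the C6 epimer mixture) adds to the C5 methyl ketone in a 6-(enolexo)-exo-trig aldol assisted by the C1 gem-dimethyl group, and alkoxide 9 then displaces chloride in a 3-exo-tet SN2 step, so carbocycle and oxirane close in one operation. The closest known reaction type is the Darzens glycidic ester condensation in its intramolecular form, which is known to build epoxide-fused cyclohexanes from halo-carbonyl/carbonyl chains. Oxirane closure requires a trans-diaxial O−/Cl pair, so C5 and C6 are set together as the cis-fused epoxide, and aldolates of the wrong relative configuration can only revert by retro-aldol. The face is controlled by C3: in the reacting chair the axial C5–O− shares its face with the axial C1 methyl and the axial substituent on C3, which must therefore be H, so OTBS sits equatorial and the oxirane forms anti to it, giving (3S,5R,6S). The step needs selectivity over β-elimination of the silyloxy group, Claisen-type attack of the C4 enolate on the ester, and 5-exo alkylation of that enolate at C6. These are held back by the poor leaving ability of OTBS at low temperature, the bulk of the tert-butyl ester and the neopentyl position of the C–Cl bond, while only the Darzens channel ends irreversibly with loss of chloride.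

Step 8
Reactants: 10 tert-butyl (1S,4S,6R)-4-[(tert-butyldimethylsilyl)oxy]-2,2,6-trimethyl-7-oxabicyclo[4.1.0]heptane-1-carboxylate
Product: 11 [(1R,4S,6R)-4-[(tert-butyldimethylsilyl)oxy]-2,2,6-trimethyl-7-oxabicyclo[4.1.0]heptan-1-yl]methanol
Conditions: LiAlH4, Et2O, 0 °C → rt; aqueous NaOH work-up
Reagents that add atoms: none
Why: Hydride reduction of the glycidic ester should stop cleanly at the primary alcohol, because the tetrasubstituted oxirane offers no carbon open to SN2 hydride attack and the silyl ether is inert (the C1 descriptor changes through priorities only).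

Step 9
Reactants: 11 [(1R,4S,6R)-4-[(tert-butyldimethylsilyl)oxy]-2,2,6-trimethyl-7-oxabicyclo[4.1.0]heptan-1-yl]methanol
Product: 12 (1S,4S,6R)-4-[(tert-butyldimethylsilyl)oxy]-2,2,6-trimethyl-7-oxabicyclo[4.1.0]heptane-1-carbaldehyde
Conditions: TPAP (cat.), NMO, 4 Å MS, CH2Cl2, rt
Reagents that add atoms: none
Why: The Ley–Griffith oxidation works under neutral conditions and should give the non-enolisable epoxy aldehyde (C7) without acid that could open the oxirane.

Step 10
Reactants: 12 (1S,4S,6R)-4-[(tert-butyldimethylsilyl)oxy]-2,2,6-trimethyl-7-oxabicyclo[4.1.0]heptane-1-carbaldehyde; 13 diethyl [(2E)-3-cyano-2-methylprop-2-en-1-yl]phosphonate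
Product: 14 (2E,4E)-5-[(1S,4S,6R)-4-[(tert-butyldimethylsilyl)oxy]-2,2,6-trimethyl-7-oxabicyclo[4.1.0]heptan-1-yl]-3-methylpenta-2,4-dienenitrile
Conditions: 13, n-BuLi, THF, −78 °C; then 12, −78 → 0 °C
Reagents that add atoms: none
Why: Horner–Wadsworth–Emmons olefination with the stabilised allylic phosphonate anion should form C7=C8 with E geometry, a reaction type established for this class of hindered epoxy aldehydes, and any 9Z isomer is removed by chromatography.

Step 11
Reactants: 14 (2E,4E)-5-[(1S,4S,6R)-4-[(tert-butyldimethylsilyl)oxy]-2,2,6-trimethyl-7-oxabicyclo[4.1.0]heptan-1-yl]-3-methylpenta-2,4-dienenitrile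
Product: 15 (2E,4E)-5-[(1S,4S,6R)-4-hydroxy-2,2,6-trimethyl-7-oxabicyclo[4.1.0]heptan-1-yl]-3-methylpenta-2,4-dienenitrile
Conditions: TBAF, THF, rt
Reagents that add atoms: none
Why: Fluoride-induced desilylation frees the C3 hydroxyl at the robust nitrile stage, where neither the oxirane nor the dienenitrile responds to fluoride.

Step 12
Reactants: 15 (2E,4E)-5-[(1S,4S,6R)-4-hydroxy-2,2,6-trimethyl-7-oxabicyclo[4.1.0]heptan-1-yl]-3-methylpenta-2,4-dienenitrile
Product: 17 (2E,4E)-5-[(1S,4S,6R)-4-hydroxy-2,2,6-trimethyl-7-oxabicyclo[4.1.0]heptan-1-yl]-3-methylpenta-2,4-dienal, via aldimine 16 (not isolated)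
Conditions: DIBAL-H (3 equiv), CH2Cl2, −78 °C; then wet silica gel, 0 °C
Reagents that add atoms: water, O
Why: Partial DIBAL-H reduction of the nitrile stops at the N-aluminated aldimine (one equivalent is used up by the hydroxyl), and near-neutral hydrolysis should release the dienal without the acid-induced 5,6- to 5,8-epoxide rearrangement.

Step 13
Reactants: 18 (±)-α-ionone
Product: 19 rac-trans-3-hydroxy-α-ionone, (3R*,6R*)
Conditions: bacterial cytochrome P450 monooxygenase (CYP101-type or engineered CYP102 variant) plus its redox partners, NADP+ (cat.), glucose dehydrogenase, D-glucose, air, phosphate buffer pH 7.5, 30 °C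
Reagents that add atoms: dioxygen, O=O
Why: Enzymatic allylic C–H hydroxylation (hydrogen abstraction and oxygen rebound) by bacterial P450 monooxygenases is known on α-ionone to attack the ring methylene C3 and to deliver oxygen opposite the C6 side chain, so the trans relation is set by the enzyme pocket in one step, which small oxidants do not achieve.

Step 14
Reactants: 19 rac-trans-3-hydroxy-α-ionone
Product: 20 (3R,6R)-3-hydroxy-α-ionone
Conditions: Pseudomonas-type lipase (AK or PS), vinyl acetate, MTBE, 30 °C, taken slightly past half conversion; chromatography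
Reagents that add atoms: none
Why: In this lipase-catalysed kinetic resolution by irreversible transesterification, the empirical size rule for lipases (CH2–CMe2 flank large, vinylic CH flank medium) predicts faster acetylation of the (3S,6S) alcohol, so the (3R,6R) alcohol should be recovered enantiopure.

Step 15
Reactants: 20 (3R,6R)-3-hydroxy-α-ionone
Product: 21 (1E)-1-[(1R,4R)-4-hydroxy-2,6,6-trimethylcyclohex-2-en-1-yl]-3-methylpenta-1,4-dien-3-ol (C3 epimers)
Conditions: vinylMgBr (2.5 equiv), THF, −30 → 0 °C; aq. NH4Cl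
Reagents that add atoms: vinylmagnesium bromide, C=C[Mg]Br
Why: Grignard 1,2-addition to the enone carbonyl (the first equivalent deprotonates the hydroxyl) gives the tertiary divinyl carbinol, whose new centre is irrelevant because it is ionised in the next step.

Step 16
Reactants: 21 (1E)-1-[(1R,4R)-4-hydroxy-2,6,6-trimethylcyclohex-2-en-1-yl]-3-methylpenta-1,4-dien-3-ol
Product: 22 [(2E,4E)-5-[(1R,4R)-4-hydroxy-2,6,6-trimethylcyclohex-2-en-1-yl]-3-methylpenta-2,4-dien-1-yl]triphenylphosphonium bromide
Conditions: PPh3·HBr (1.0 equiv), CH2Cl2, 0 °C → rt; crystallisation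
Reagents that add atoms: triphenylphosphine hydrobromide, [Br-].c1ccccc1[PH+](c1ccccc1)c1ccccc1
Why: In this SN1′-type phosphonium salt formation the tertiary bis-allylic alcohol should ionise far faster than the secondary ring alcohol, and PPh3 captures the pentadienyl cation at its unhindered terminus C11', the 9'E salt being purified by crystallisation.

Step 17
Reactants: 22 C15 ε-phosphonium bromide; 23 (2E,4E,6E)-2,7-dimethylocta-2,4,6-trienedial
Product: 24 (3R,6R)-3-hydroxy-12'-apo-ε-caroten-12'-al
Conditions: 23 (excess), NaOMe, CH2Cl2/MeOH, 0 °C → rt; then brief reflux in EtOH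
Reagents that add atoms: none
Why: Wittig olefination of the semi-stabilised ylide with an excess of the symmetrical dialdehyde should stop at mono-condensation and form C11'=C12', with the hindered Z isomer reverting to E on heating and the free hydroxyl tolerated.

Step 18
Reactants: 24 (3R,6R)-3-hydroxy-12'-apo-ε-caroten-12'-al
Product: 25 (3R,6R)-12'-apo-ε-carotene-3,12'-diol
Conditions: NaBH4, EtOH/THF, 0 °C
Reagents that add atoms: none
Why: Borohydride 1,2-reduction of the polyenal gives the primary polyenyl alcohol without touching the polyene or the stereocentres.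

Step 19
Reactants: 25 (3R,6R)-12'-apo-ε-carotene-3,12'-diol
Product: 26 [(3R,6R)-3-hydroxy-12'-apo-ε-caroten-12'-yl]triphenylphosphonium bromide
Conditions: PPh3·HBr (1.0 equiv), CH2Cl2, 0 °C, dark
Reagents that add atoms: triphenylphosphine hydrobromide, [Br-].c1ccccc1[PH+](c1ccccc1)c1ccccc1
Why: This is SN1-type phosphonium salt formation, in which the primary alcohol conjugated with five double bonds should ionise much more easily than the carbinol of step 16 and hence than the ring allylic alcohol, so one equivalent of the mild acid salt is consumed at the chain terminus.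

Step 20
Reactants: 26 C25 ε-phosphonium bromide; 17 C15 epoxy-hydroxy-dienal
Product: 27 (3S,5R,6S,3'R,6'R)-5,6-epoxy-5,6-dihydro-β,ε-carotene-3,3'-diol (lutein 5,6-epoxide)
Conditions: NaOMe, CH2Cl2/MeOH, 0 °C → rt, dark; then brief reflux in EtOH, crystallisation
Reagents that add atoms: none
Why: Wittig olefination joins C11 and C12 under basic conditions that leave oxirane, hydroxyls and all five stereocentres untouched, and the hindered 11Z isomer should revert to all-E on gentle heating in a neutral solvent.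

Step 21
Reactants: 27 lutein 5,6-epoxide
Product: 28 (3S,5R,6S,3'R,6'R)-5,6-epoxy-5,6-dihydro-β,ε-carotene-3,3'-diyl dipalmitate (target)
Conditions: palmitic anhydride (3 equiv), DMAP, Et3N, CH2Cl2, rt, Ar, dark
Reagents that add atoms: palmitic anhydride, CCCCCCCCCCCCCCCC(=O)OC(=O)CCCCCCCCCCCCCCC
Why: DMAP-catalysed acyl transfer esterifies both secondary hydroxyls at oxygen, so C3 and C3' keep their configuration, and the anhydride/amine medium avoids the free HCl that would trigger the furanoid rearrangement of the 5,6-epoxide.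

**Compound list**
1 | 3,3-dimethylpent-4-enoic acid | C=CC(C)(C)CC(=O)O | starting material
2 | tert-butyl 3,3-dimethylpent-4-enoate | C=CC(C)(C)CC(=O)OC(C)(C)C | intermediate
3 | tert-butyl 3,3-dimethyl-5-oxopentanoate | O=CCC(C)(C)CC(=O)OC(C)(C)C | intermediate
4 | tert-butyl (5R)-5-hydroxy-3,3,7-trimethyloct-7-enoate | O[C@H](CC(C)=C)CC(C)(C)CC(=O)OC(C)(C)C | intermediate
5 | tert-butyl (5R)-5-[(tert-butyldimethylsilyl)oxy]-3,3,7-trimethyloct-7-enoate | CC(C)(C)[Si](C)(C)O[C@H](CC(C)=C)CC(C)(C)CC(=O)OC(C)(C)C | intermediate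
6 | tert-butyl (5R)-5-[(tert-butyldimethylsilyl)oxy]-2-chloro-3,3,7-trimethyloct-7-enoate (C2 epimers) | CC(C)(C)[Si](C)(C)O[C@H](CC(C)=C)CC(C)(C)C(Cl)C(=O)OC(C)(C)C | intermediate
7 | secondary ozonide, tert-butyl (5S)-5-[(tert-butyldimethylsilyl)oxy]-2-chloro-3,3-dimethyl-6-(3-methyl-1,2,4-trioxolan-3-yl)hexanoate (not isolated) | CC(C)(C)[Si](C)(C)O[C@H](CC1(C)OCOO1)CC(C)(C)C(Cl)C(=O)OC(C)(C)C | intermediate
8 | tert-butyl (5S)-5-[(tert-butyldimethylsilyl)oxy]-2-chloro-3,3-dimethyl-7-oxooctanoate (C2 epimers) | CC(C)(C)[Si](C)(C)O[C@H](CC(C)=O)CC(C)(C)C(Cl)C(=O)OC(C)(C)C | intermediate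
9 | chlorohydrin alkoxide, potassium salt of tert-butyl (1R,2R,4S)-4-[(tert-butyldimethylsilyl)oxy]-1-chloro-2-hydroxy-2,6,6-trimethylcyclohexane-1-carboxylate; O− and Cl trans-diaxial, O− anti to OTBS (not isolated) | [K+].CC(C)(C)[Si](C)(C)O[C@H]1CC(C)(C)[C@@](C(=O)OC(C)(C)C)(Cl)[C@](C)([O-])C1 | intermediate
10 | tert-butyl (1S,4S,6R)-4-[(tert-butyldimethylsilyl)oxy]-2,2,6-trimethyl-7-oxabicyclo[4.1.0]heptane-1-carboxylate | CC(C)(C)[Si](C)(C)O[C@H]1CC(C)(C)[C@]2(C(=O)OC(C)(C)C)O[C@]2(C)C1 | intermediate
11 | [(1R,4S,6R)-4-[(tert-butyldimethylsilyl)oxy]-2,2,6-trimethyl-7-oxabicyclo[4.1.0]heptan-1-yl]methanol | CC(C)(C)[Si](C)(C)O[C@H]1CC(C)(C)[C@]2(CO)O[C@]2(C)C1 | intermediate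
12 | (1S,4S,6R)-4-[(tert-butyldimethylsilyl)oxy]-2,2,6-trimethyl-7-oxabicyclo[4.1.0]heptane-1-carbaldehyde | CC(C)(C)[Si](C)(C)O[C@H]1CC(C)(C)[C@]2(C=O)O[C@]2(C)C1 | intermediate
13 | diethyl [(2E)-3-cyano-2-methylprop-2-en-1-yl]phosphonate | CCOP(=O)(OCC)C/C(C)=C/C#N | starting material
14 | (2E,4E)-5-[(1S,4S,6R)-4-[(tert-butyldimethylsilyl)oxy]-2,2,6-trimethyl-7-oxabicyclo[4.1.0]heptan-1-yl]-3-methylpenta-2,4-dienenitrile | CC(C)(C)[Si](C)(C)O[C@H]1CC(C)(C)[C@]2(/C=C/C(C)=C/C#N)O[C@]2(C)C1 | intermediate
15 | (2E,4E)-5-[(1S,4S,6R)-4-hydroxy-2,2,6-trimethyl-7-oxabicyclo[4.1.0]heptan-1-yl]-3-methylpenta-2,4-dienenitrile | O[C@H]1CC(C)(C)[C@]2(/C=C/C(C)=C/C#N)O[C@]2(C)C1 | intermediate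
16 | aldimine of 17, present as its N-diisobutylaluminium derivative (not isolated) | O[C@H]1CC(C)(C)[C@]2(/C=C/C(C)=C/C=N)O[C@]2(C)C1 | intermediate
17 | (2E,4E)-5-[(1S,4S,6R)-4-hydroxy-2,2,6-trimethyl-7-oxabicyclo[4.1.0]heptan-1-yl]-3-methylpenta-2,4-dienal | O[C@H]1CC(C)(C)[C@]2(/C=C/C(C)=C/C=O)O[C@]2(C)C1 | intermediate
18 | (±)-α-ionone, (3E)-4-(2,6,6-trimethylcyclohex-2-en-1-yl)but-3-en-2-one | CC(=O)/C=C/C1C(C)=CCCC1(C)C | starting material
19 | rac-trans-3-hydroxy-α-ionone (both enantiomers written) | CC(=O)/C=C/[C@H]1C(C)=C[C@H](O)CC1(C)C.CC(=O)/C=C/[C@@H]1C(C)=C[C@@H](O)CC1(C)C | intermediate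
20 | (3R,6R)-3-hydroxy-α-ionone | CC(=O)/C=C/[C@H]1C(C)=C[C@H](O)CC1(C)C | intermediate
21 | (1E)-1-[(1R,4R)-4-hydroxy-2,6,6-trimethylcyclohex-2-en-1-yl]-3-methylpenta-1,4-dien-3-ol (C3 epimers) | C=CC(C)(O)/C=C/[C@H]1C(C)=C[C@H](O)CC1(C)C | intermediate
22 | [(2E,4E)-5-[(1R,4R)-4-hydroxy-2,6,6-trimethylcyclohex-2-en-1-yl]-3-methylpenta-2,4-dien-1-yl]triphenylphosphonium bromide | [Br-].c1ccccc1[P+](c1ccccc1)(c1ccccc1)C/C=C(C)/C=C/[C@H]1C(C)=C[C@H](O)CC1(C)C | intermediate
23 | (2E,4E,6E)-2,7-dimethylocta-2,4,6-trienedial | O=C/C(C)=C/C=C/C=C(C)/C=O | starting material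
24 | (3R,6R)-3-hydroxy-12'-apo-ε-caroten-12'-al | O=C/C(C)=C/C=C/C=C(C)/C=C/C=C(C)/C=C/[C@H]1C(C)=C[C@H](O)CC1(C)C | intermediate
25 | (3R,6R)-12'-apo-ε-carotene-3,12'-diol | OC/C(C)=C/C=C/C=C(C)/C=C/C=C(C)/C=C/[C@H]1C(C)=C[C@H](O)CC1(C)C | intermediate
26 | [(3R,6R)-3-hydroxy-12'-apo-ε-caroten-12'-yl]triphenylphosphonium bromide | [Br-].c1ccccc1[P+](c1ccccc1)(c1ccccc1)C/C(C)=C/C=C/C=C(C)/C=C/C=C(C)/C=C/[C@H]1C(C)=C[C@H](O)CC1(C)C | intermediate
27 | (3S,5R,6S,3'R,6'R)-5,6-epoxy-5,6-dihydro-β,ε-carotene-3,3'-diol | O[C@H]1CC(C)(C)[C@]2(/C=C/C(C)=C/C=C/C(C)=C/C=C/C=C(C)/C=C/C=C(C)/C=C/[C@H]3C(C)=C[C@H](O)CC3(C)C)O[C@]2(C)C1 | intermediate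
28 | (3S,5R,6S,3'R,6'R)-5,6-epoxy-5,6-dihydro-β,ε-carotene-3,3'-diyl dipalmitate | CCCCCCCCCCCCCCCC(=O)O[C@H]1CC(C)(C)[C@]2(/C=C/C(C)=C/C=C/C(C)=C/C=C/C=C(C)/C=C/C=C(C)/C=C/[C@H]3C(C)=C[C@H](OC(=O)CCCCCCCCCCCCCCC)CC3(C)C)O[C@]2(C)C1 | target

**Step count**
Total: 21 steps. Longest linear sequence: 14 steps (steps 1–12, 20, 21).

**Steps most likely to fail**

1. Step 7. β-Elimination of the silyloxy group from the ketone enolate, or unproductive enolate equilibration, could outrun the hindered C5–C6 bond formation.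
   - The fallback sets out from 8 and rejoins at 11, making the C5–C6 bond reductively and placing the oxygen afterwards.
   - SmI2 (THF/HMPA, −78 °C) converts the C–Cl bond of 8 into a samarium enolate under non-basic conditions. An intramolecular Reformatsky reaction should then give tert-butyl (4S)-4-[(tert-butyldimethylsilyl)oxy]-2-hydroxy-2,6,6-trimethylcyclohexane-1-carboxylate F1.
   - Dehydration (SOCl2, pyridine, then DBU to bring the double bond into conjugation) gives tert-butyl (4R)-4-[(tert-butyldimethylsilyl)oxy]-2,6,6-trimethylcyclohex-1-ene-1-carboxylate F2.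
   - DIBAL-H gives [(4R)-4-[(tert-butyldimethylsilyl)oxy]-2,6,6-trimethylcyclohex-1-en-1-yl]methanol F3.
   - Sharpless asymmetric epoxidation (Ti(OiPr)4, D-(−)-diethyl tartrate, t-BuOOH) delivers oxygen anti to the silyloxy group and gives 11.

2. Step 19. Acid-promoted ionisation of the ring allylic C3'–OH (substitution, dehydration or epimerisation) could compete with ionisation at the chain terminus.
   - The fallback sets out from 17 and 24 and rejoins at 27. It reverses the polarity of the last coupling, so no acid meets the ε ring after step 16.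
   - NaBH4 reduces 17 to (2E,4E)-5-[(1S,4S,6R)-4-hydroxy-2,2,6-trimethyl-7-oxabicyclo[4.1.0]heptan-1-yl]-3-methylpenta-2,4-dien-1-ol F4.
   - A Mitsunobu reaction at the primary allylic hydroxyl (2-mercaptobenzothiazole, PPh3, DIAD, 0 °C) gives the benzothiazolyl sulfide F5.
   - Molybdate-catalysed H2O2 oxidation gives the benzothiazolyl sulfone F6.
   - Julia–Kocienski olefination of F6 with aldehyde 24 (LiHMDS in excess to cover the two hydroxyls, THF, −78 °C), followed by thermal Z-to-E equilibration, gives 27.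

3. Step 14. The lipase could discriminate the enantiomers insufficiently, or in the inverted sense.
   - The fallback sets out from 19 and rejoins at 20, replacing the kinetic resolution by separation of diastereomers.
   - Steglich esterification of 19 with (S)-methoxy(phenyl)acetic acid (DCC, DMAP) gives the (3R,6R)-3-hydroxy-α-ionone (S)-O-methylmandelate F7 and the (3S,6S)-3-hydroxy-α-ionone (S)-O-methylmandelate F8.
   - The two esters are separated by chromatography or crystallisation, and mild methanolysis of F7 (K2CO3, MeOH, 0 °C) releases 20.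

**Further compounds**
F1 | step 7 | tert-butyl (4S)-4-[(tert-butyldimethylsilyl)oxy]-2-hydroxy-2,6,6-trimethylcyclohexane-1-carboxylate | CC(C)(C)[Si](C)(C)O[C@H]1CC(C)(C)C(C(=O)OC(C)(C)C)C(C)(O)C1
F2 | step 7 | tert-butyl (4R)-4-[(tert-butyldimethylsilyl)oxy]-2,6,6-trimethylcyclohex-1-ene-1-carboxylate | CC(C)(C)[Si](C)(C)O[C@H]1CC(C)(C)C(C(=O)OC(C)(C)C)=C(C)C1
F3 | step 7 | [(4R)-4-[(tert-butyldimethylsilyl)oxy]-2,6,6-trimethylcyclohex-1-en-1-yl]methanol | CC(C)(C)[Si](C)(C)O[C@H]1CC(C)(C)C(CO)=C(C)C1
F4 | step 19 | (2E,4E)-5-[(1S,4S,6R)-4-hydroxy-2,2,6-trimethyl-7-oxabicyclo[4.1.0]heptan-1-yl]-3-methylpenta-2,4-dien-1-ol | O[C@H]1CC(C)(C)[C@]2(/C=C/C(C)=C/CO)O[C@]2(C)C1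
F5 | step 19 | benzothiazol-2-yl sulfide of F4 | O[C@H]1CC(C)(C)[C@]2(/C=C/C(C)=C/CSc3nc4ccccc4s3)O[C@]2(C)C1
F6 | step 19 | benzothiazol-2-yl sulfone of F4 | O[C@H]1CC(C)(C)[C@]2(/C=C/C(C)=C/CS(=O)(=O)c3nc4ccccc4s3)O[C@]2(C)C1
F7 | step 14 | (3R,6R)-3-hydroxy-α-ionone (S)-O-methylmandelate | CC(=O)/C=C/[C@H]1C(C)=C[C@H](OC(=O)[C@@H](OC)c2ccccc2)CC1(C)C
F8 | step 14 | (3S,6S)-3-hydroxy-α-ionone (S)-O-methylmandelate | CC(=O)/C=C/[C@@H]1C(C)=C[C@@H](OC(=O)[C@@H](OC)c2ccccc2)CC1(C)C
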